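**Retrosynthetic overview**
- Target ⇒ its tri-O-benzyl ether (global hydrogenolysis last) ⇒ the C9'' ethyl ester (chemoselective reduction).
- Both stereocentres (C7'', C8'') ⇒ one dynamic-kinetic-resolution asymmetric transfer hydrogenation of a racemic, stereolabile α-aryloxy-β-keto ester (the proposed new step).
- C8''–O–C4' ether ⇒ SN2 of 5,7-di-O-benzyltricin (free 4'-OH) on an α-bromo-β-keto ester made from 4'-(benzyloxy)acetophenone.
- Tricin core ⇒ chalcone from 2-hydroxy-4,6-bis(benzyloxy)acetophenone and MOM-protected syringaldehyde.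
- Ring order: only ring C (the pyranone) is built, early, by I2/DMSO oxidative cyclisation; rings A, B and the p-hydroxyphenyl ring are purchased.

Assumption: the SMILES is taken as definitive; it is the threo (syn) 7''S,8''S isomer, consistent with the name.

**Step 1**
Reactants: 1, 2',4',6'-trihydroxyacetophenone; 2, benzyl bromide
Product: 3, 1-[2,4-bis(benzyloxy)-6-hydroxyphenyl]ethanone
Conditions: BnBr (2.05 equiv), K2CO3, DMF, 0 °C → rt
Reagents that add atoms: benzyl bromide, BrCc1ccccc1
Why: Williamson etherification stops at the dibenzyl ether because the remaining ortho-OH is hydrogen-bonded to the acetyl carbonyl and poorly nucleophilic.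

**Step 2**
Reactants: 4, syringaldehyde; 5, chloromethyl methyl ether
Product: 6, 3,5-dimethoxy-4-(methoxymethoxy)benzaldehyde
Conditions: MOMCl, i-Pr2NEt, CH2Cl2, 0 °C → rt
Reagents that add atoms: chloromethyl methyl ether, COCCl
Why: O-alkylation (MOM protection) of the phenol prevents phenoxide deactivation of the aldehyde in the base-mediated condensation that follows.

**Step 3**
Reactants: 3, 1-[2,4-bis(benzyloxy)-6-hydroxyphenyl]ethanone; 6, 3,5-dimethoxy-4-(methoxymethoxy)benzaldehyde
Product: 7, (E)-1-[2,4-bis(benzyloxy)-6-hydroxyphenyl]-3-[3,5-dimethoxy-4-(methoxymethoxy)phenyl]prop-2-en-1-one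
Conditions: 50% aq KOH, EtOH/THF, rt, 24–48 h
Reagents that add atoms: none (both partners are the listed reactants)
Why: Claisen–Schmidt condensation between the only enolisable ketone and a non-enolisable aldehyde gives the E-chalcone by E1cB dehydration; benzyl and MOM ethers are base-stable.

**Step 4**
Reactants: 7, the 2'-hydroxychalcone
Product: 8, 5,7-bis(benzyloxy)-2-[3,5-dimethoxy-4-(methoxymethoxy)phenyl]-4H-chromen-4-one
Conditions: I2 (10 mol %), DMSO, 120 °C, 3 h
Reagents that add atoms: none
Why: I2/DMSO oxidative cyclisation (6-endo oxa-Michael to the flavanone, α-iodination, HI loss, DMSO re-oxidising HI) forms ring C; benzyl ethers survive, and any partial MOM loss is harmless because the MOM group is removed next.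

**Step 5**
Reactants: 8, the 4'-O-MOM flavone
Product: 9, 5,7-bis(benzyloxy)-2-(4-hydroxy-3,5-dimethoxyphenyl)-4H-chromen-4-one (5,7-di-O-benzyltricin)
Conditions: 2 M HCl, MeOH/THF, 45 °C
Reagents that add atoms: none
Why: mild acid acetal hydrolysis removes the MOM ether selectively and leaves the benzyl aryl ethers, unmasking the 4'-OH as the only free phenol.

**Step 6**
Reactants: 10, 4'-(benzyloxy)acetophenone; 11, diethyl carbonate
Product: 12, ethyl 3-[4-(benzyloxy)phenyl]-3-oxopropanoate
Conditions: NaH (2.5 equiv), (EtO)2CO, THF, reflux; then AcOH quench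
Reagents that add atoms: diethyl carbonate, CCOC(=O)OCC
Why: crossed Claisen condensation (C-ethoxycarbonylation of the ketone enolate) is driven to completion by deprotonation of the β-keto ester product.

**Step 7**
Reactants: 12, the β-keto ester
Product: 13, ethyl 2-bromo-3-[4-(benzyloxy)phenyl]-3-oxopropanoate (racemic)
Conditions: NBS (1.0 equiv), NH4OAc (10 mol %), Et2O, rt
Reagents that add atoms: N-bromosuccinimide, O=C1CCC(=O)N1Br
Why: electrophilic α-bromination of the enol is much faster than bromination of the acyl-deactivated arene, and one equivalent of NBS limits it to the monobromide.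

**Step 8**
Reactants: 9, 5,7-di-O-benzyltricin; 13, the α-bromo-β-keto ester
Product: 14, ethyl 3-[4-(benzyloxy)phenyl]-2-{4-[5,7-bis(benzyloxy)-4-oxo-4H-chromen-2-yl]-2,6-dimethoxyphenoxy}-3-oxopropanoate (racemic, stereolabile at C2)
Conditions: K2CO3, DMF, rt, 12 h
Reagents that add atoms: none (both partners are the listed reactants)
Why: Williamson-type SN2 displacement of the doubly activated α-bromide by the 4'-phenoxide forms the C8''–O–C4' bond; the new centre is deliberately left racemic and enolisable for the next step.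

**Step 9 (key step)**
Reactants: 14, the racemic α-aryloxy-β-keto ester
Product: 15, ethyl (2R,3S)-3-[4-(benzyloxy)phenyl]-2-{4-[5,7-bis(benzyloxy)-4-oxo-4H-chromen-2-yl]-2,6-dimethoxyphenoxy}-3-hydroxypropanoate (syn)
Conditions: RuCl[(R,R)-TsDPEN](p-cymene) (2–5 mol %), HCO2H/Et3N (5:2), CH2Cl2, 30 °C, 24–48 h
Reagents that add atoms: none
Why: Proposed new method: Ru(II)/TsDPEN dynamic-kinetic-resolution asymmetric transfer hydrogenation of an α-(2,6-dimethoxyaryloxy)-β-keto ester carrying a chromone — C2 of 14 epimerises through its enol in HCO2H/Et3N faster than the ketone is reduced; the (R,R)-Ru–H/N–H outer-sphere six-membered transition state (CH/π contact between the η6-arene and the 4-benzyloxyphenyl ring) delivers hydride to the ketone face that gives 3S; the faster-reacting C2 epimer is the one that holds the C–OAr bond antiperiplanar to the incoming hydride (polar Felkin–Anh), giving the syn (2R,3S) alcohol, after which C2 is no longer acidic and both centres are fixed; the chromone carbonyl is a donor-substituted vinylogous ester and should not accept hydride under these conditions; the closest known reaction type is Noyori–Ikariya DKR transfer hydrogenation of α-alkoxy- and α-amido-β-keto esters (syn-selective for α-alkoxy aryl ketones), which to my knowledge has not been shown for α-aryloxy substrates of this hindered, flavone-bearing kind.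

**Step 10**
Reactants: 15, the syn β-hydroxy ester
Product: 16, 5,7-bis(benzyloxy)-2-[4-({(1S,2S)-1-[4-(benzyloxy)phenyl]-1,3-dihydroxypropan-2-yl}oxy)-3,5-dimethoxyphenyl]-4H-chromen-4-one
Conditions: NaBH4, CaCl2, THF/EtOH, 0 °C → rt
Reagents that add atoms: none
Why: chemoselective borohydride reduction of the activated α-aryloxy-β-hydroxy ester, with the flavone (a γ-pyrone, classically inert to borohydride) untouched; no bond to either stereocentre is broken, and the 2R → 8''S change is only a CIP-priority change.

**Step 11**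
Reactants: 16, the tri-O-benzyl ether
Product: 17, (−)-(7''S,8''S)-4'',5,7-trihydroxy-3',5'-dimethoxy-4',8''-oxyflavonolignan-7'',9''-diol (target)
Conditions: H2 (1 atm), 10% Pd/C, THF/MeOH, rt, stopped at full debenzylation
Reagents that add atoms: none
Why: neutral catalytic hydrogenolysis cleaves the three benzyl aryl ethers faster than it touches the secondary benzylic alcohol or the flavone C2=C3 bond, so both stereocentres are retained.

**Compound list**
1 | 2',4',6'-trihydroxyacetophenone | CC(=O)c1c(O)cc(O)cc1O | starting material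
2 | benzyl bromide | BrCc1ccccc1 | starting material
3 | 1-[2,4-bis(benzyloxy)-6-hydroxyphenyl]ethanone | CC(=O)c1c(O)cc(OCc2ccccc2)cc1OCc1ccccc1 | intermediate
4 | syringaldehyde | COc1cc(C=O)cc(OC)c1O | starting material
5 | chloromethyl methyl ether | COCCl | starting material
6 | 3,5-dimethoxy-4-(methoxymethoxy)benzaldehyde | COCOc1c(OC)cc(C=O)cc1OC | intermediate
7 | (E)-1-[2,4-bis(benzyloxy)-6-hydroxyphenyl]-3-[3,5-dimethoxy-4-(methoxymethoxy)phenyl]prop-2-en-1-one | COCOc1c(OC)cc(/C=C/C(=O)c2c(O)cc(OCc3ccccc3)cc2OCc2ccccc2)cc1OC | intermediate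
8 | 5,7-bis(benzyloxy)-2-[3,5-dimethoxy-4-(methoxymethoxy)phenyl]-4H-chromen-4-one | COCOc1c(OC)cc(-c2cc(=O)c3c(OCc4ccccc4)cc(OCc4ccccc4)cc3o2)cc1OC | intermediate
9 | 5,7-bis(benzyloxy)-2-(4-hydroxy-3,5-dimethoxyphenyl)-4H-chromen-4-one | COc1cc(-c2cc(=O)c3c(OCc4ccccc4)cc(OCc4ccccc4)cc3o2)cc(OC)c1O | intermediate
10 | 4'-(benzyloxy)acetophenone | CC(=O)c1ccc(OCc2ccccc2)cc1 | starting material
11 | diethyl carbonate | CCOC(=O)OCC | starting material
12 | ethyl 3-[4-(benzyloxy)phenyl]-3-oxopropanoate | CCOC(=O)CC(=O)c1ccc(OCc2ccccc2)cc1 | intermediate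
13 | ethyl 2-bromo-3-[4-(benzyloxy)phenyl]-3-oxopropanoate (racemic) | CCOC(=O)C(Br)C(=O)c1ccc(OCc2ccccc2)cc1 | intermediate
14 | ethyl 3-[4-(benzyloxy)phenyl]-2-{4-[5,7-bis(benzyloxy)-4-oxo-4H-chromen-2-yl]-2,6-dimethoxyphenoxy}-3-oxopropanoate (racemic) | COc1cc(-c2cc(=O)c3c(OCc4ccccc4)cc(OCc4ccccc4)cc3o2)cc(OC)c1OC(C(=O)OCC)C(=O)c1ccc(OCc2ccccc2)cc1 | intermediate
15 | ethyl (2R,3S)-3-[4-(benzyloxy)phenyl]-2-{4-[5,7-bis(benzyloxy)-4-oxo-4H-chromen-2-yl]-2,6-dimethoxyphenoxy}-3-hydroxypropanoate | COc1cc(-c2cc(=O)c3c(OCc4ccccc4)cc(OCc4ccccc4)cc3o2)cc(OC)c1O[C@@H](C(=O)OCC)[C@@H](O)c1ccc(OCc2ccccc2)cc1 | intermediate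
16 | 5,7-bis(benzyloxy)-2-[4-({(1S,2S)-1-[4-(benzyloxy)phenyl]-1,3-dihydroxypropan-2-yl}oxy)-3,5-dimethoxyphenyl]-4H-chromen-4-one | COc1cc(-c2cc(=O)c3c(OCc4ccccc4)cc(OCc4ccccc4)cc3o2)cc(OC)c1O[C@@H](CO)[C@@H](O)c1ccc(OCc2ccccc2)cc1 | intermediate
17 | (−)-(7''S,8''S)-4'',5,7-trihydroxy-3',5'-dimethoxy-4',8''-oxyflavonolignan-7'',9''-diol | COc1cc(-c2cc(=O)c3c(O)cc(O)cc3o2)cc(OC)c1O[C@@H](CO)[C@@H](O)c1ccc(O)cc1 | target

**Totals**
Total steps: 11. Longest linear sequence: 8 steps (Steps 1, 3, 4, 5, 8, 9, 10, 11).

**Three steps most likely to fail**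
1. Step 9 (proposed new DKR transfer hydrogenation): it could give poor syn:anti or ee with the bulky aryloxy group, or slow reduction of the electron-rich ketone. Fallback (known chemistry): Evans boron syn-aldol. O-alkylate 9 with ethyl bromoacetate and saponify, attach the acid to (R)-4-benzyloxazolidin-2-one, run the Bu2BOTf/i-Pr2NEt aldol with 4-(benzyloxy)benzaldehyde to get the syn adduct with the 7''S,8''S sense, then remove the auxiliary reductively with NaBH4 to reach 16.
2. Step 8 (SN2 of the di-ortho-substituted phenoxide on a secondary bromide): it could be slow or divert to bromine transfer. Fallback: make the same C–O bond by Rh2(OAc)4-catalysed carbenoid O–H insertion of phenol 9 into ethyl 2-diazo-3-[4-(benzyloxy)phenyl]-3-oxopropanoate (diazo transfer to 12 with p-ABSA/Et3N).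
3. Step 11 (global hydrogenolysis): the p-hydroxybenzylic C7''–OH could be hydrogenolysed or the flavone C2=C3 reduced. Fallback: a silyl end-game. Use 7-O-TIPS-tricin (from tricin, TIPSCl, imidazole) and the bromo keto ester from 4'-(triisopropylsilyloxy)acetophenone, carry them through Steps 8–10, and deprotect with TBAF/AcOH instead of H2/Pd.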